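**Retrosynthetic overview**

1. Target ⇒ C4–O ester bond: Mitsunobu inversion of a (4S)-hydroxy germacranolide core with a bis-silylated (Z)-hydroxy acid, then global desilylation.
2. Core ⇒ an open-chain aldehyde carrying a 5-alkenyl-3-(bromomethyl)butenolide. A chromium-mediated Barbier allylation forms the C3a–C11a bond and closes the ten-membered carbocycle; the new alkoxide then relactonises to the trans C11a-lactone and frees C4–OH.
3. Butenolide ⇒ carbonylative lactonisation of a (Z)-iodo dienol ⇐ trans-hydroalumination/iodination of a propargylic alcohol ⇐ asymmetric alkynylation of a C9 enal.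
4. Enal ⇒ Negishi union of a citronellal-derived alkylzinc (brings the C10 methyl stereocentre) with a (Z)-β-iodoenal from but-2-yne-1,4-diol; the same iodo alcohol also gives the side-chain acid.
5. Ring order: temporary butenolide (template) → carbocycle → γ-lactone, the last two in the same operation.

Assumptions: (S)-citronellal of ≥97% ee is used; (R,R)-ProPhenol is taken to give the 4S carbinol in step 8 (Mosher check, otherwise the antipodal ligand); the oxan-2-yl (THP) acetal carbon is an epimer mixture and is left unspecified; locants C3a, C4, C5=C6, C10, C11a follow the cyclodeca[b]furan-2-one numbering of the target; TBS = tert-butyl(dimethyl)silyl, TES = triethylsilyl.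

**Route**

Step 1
Reactants: 1 (S)-citronellal
Product: 2 (6S)-8,8-dimethoxy-2,6-dimethyloct-2-ene
Conditions: HC(OMe)3, PPTS (cat.), MeOH, 25 °C
Reagents that add atoms: trimethyl orthoformate, COC(OC)OC
Why: Acid-catalysed acetalisation masks the aldehyde (future C11a) while the methyl stereocentre (future C10) is taken unchanged from the chiral pool.

Step 2
Reactants: 2 (6S)-8,8-dimethoxy-2,6-dimethyloct-2-ene
Product: 4 (4S)-6,6-dimethoxy-4-methylhexan-1-ol, via (4S)-6,6-dimethoxy-4-methylhexanal 3 (not isolated)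
Conditions: O3, CH2Cl2–MeOH, −78 °C; then NaBH4, −78 → 0 °C
Reagents that add atoms: ozone, [O-][O+]=O
Why: Ozonolysis of the only C=C bond followed by in situ borohydride reduction of aldehyde 3 gives the primary alcohol without touching the acetal or the stereocentre.

Step 3
Reactants: 4 (4S)-6,6-dimethoxy-4-methylhexan-1-ol
Product: 5 (3S)-6-iodo-1,1-dimethoxy-3-methylhexane
Conditions: I2, PPh3, imidazole, CH2Cl2, 0 → 25 °C
Reagents that add atoms: iodine, II
Why: Appel-type iodination (SN2 on the oxyphosphonium) under imidazole-buffered, acetal-safe conditions.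

Step 4
Reactants: 6 but-2-yne-1,4-diol
Product: 7 4-(TBS-oxy)but-2-yn-1-ol
Conditions: NaH (1.0 equiv), THF, 0 °C; TBSCl (1.0 equiv), 0 → 25 °C
Reagents that add atoms: tert-butyldimethylsilyl chloride, CC(C)(C)[Si](C)(C)Cl
Why: Monosilylation of a symmetrical diol through its monosodium alkoxide (McDougal protocol).

Step 5
Reactants: 7 4-(TBS-oxy)but-2-yn-1-ol
Product: 9 (2Z)-4-(TBS-oxy)-3-iodobut-2-en-1-ol, via cyclic sodium alkenylaluminate 8 (not isolated)
Conditions: NaAlH2(OCH2CH2OMe)2, THF, 0 → 25 °C; then I2, −78 → 0 °C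
Reagents that add atoms: iodine, II
Why: Hydroxyl-directed trans-hydroalumination puts aluminium on the distal alkyne carbon (five-membered alanate 8), and iodinolysis with retention gives the (Z)-iodide whose geometry becomes that of the C5=C6 ring alkene.

Step 6
Reactants: 9 (2Z)-4-(TBS-oxy)-3-iodobut-2-en-1-ol
Product: 10 (2Z)-4-(TBS-oxy)-3-iodobut-2-enal
Conditions: MnO2, CH2Cl2, 25 °C
Reagents that add atoms: none
Why: MnO2 oxidises only the allylic alcohol and leaves the silyl ether and the vinyl iodide geometry intact.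

Step 7
Reactants: 5 (3S)-6-iodo-1,1-dimethoxy-3-methylhexane; 10 (2Z)-4-(TBS-oxy)-3-iodobut-2-enal
Product: 12 (2E,7S)-3-(TBS-oxymethyl)-9,9-dimethoxy-7-methylnon-2-enal, via alkylzinc iodide 11 (not isolated)
Conditions: 5, Zn dust, LiCl, THF, 40 °C; then 10, Pd(dppf)Cl2 (5 mol %), THF, 25 °C
Reagents that add atoms: none
Why: Negishi sp3–sp2 cross-coupling of alkylzinc 11 with the activated vinyl iodide proceeds with retention, so the alkyl chain ends up cis to the formyl group (5E in the target).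

Step 8
Reactants: 12 (2E,7S)-3-(TBS-oxymethyl)-9,9-dimethoxy-7-methylnon-2-enal; 13 2-(prop-2-yn-1-yloxy)oxane
Product: 14 (4S,5E,10S)-6-(TBS-oxymethyl)-12,12-dimethoxy-10-methyl-1-(oxan-2-yloxy)dodec-5-en-2-yn-4-ol
Conditions: (R,R)-ProPhenol (20 mol %), Me2Zn (3 equiv), Ph3PO (40 mol %), toluene, 0 °C
Reagents that add atoms: none
Why: Trost ProPhenol dinuclear-zinc asymmetric alkynylation of an enal, in which the ligand selects the aldehyde face and sets the 4S carbinol (future C4, deliberately the epimer of the target because step 16 inverts it).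

Step 9
Reactants: 14 (4S,5E,10S)-6-(TBS-oxymethyl)-12,12-dimethoxy-10-methyl-1-(oxan-2-yloxy)dodec-5-en-2-yn-4-ol
Product: 16 (2Z,4S,5E,10S)-6-(TBS-oxymethyl)-2-iodo-12,12-dimethoxy-10-methyl-1-(oxan-2-yloxy)dodeca-2,5-dien-4-ol, via cyclic sodium alkenylaluminate 15 (not isolated)
Conditions: NaAlH2(OCH2CH2OMe)2, THF, 0 → 25 °C; then I2, −78 → −20 °C
Reagents that add atoms: iodine, II
Why: Alkoxide-directed trans-hydroalumination/iodination as in step 5 (the ether oxygen does not direct) gives the (2Z)-iodide with iodine cis to the carbinol carbon, C4 being untouched.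

Step 10
Reactants: 16 (2Z,4S,5E,10S)-6-(TBS-oxymethyl)-2-iodo-12,12-dimethoxy-10-methyl-1-(oxan-2-yloxy)dodeca-2,5-dien-4-ol
Product: 17 (5S)-5-[(1E,6S)-2-(TBS-oxymethyl)-8,8-dimethoxy-6-methyloct-1-en-1-yl]-3-[(oxan-2-yloxy)methyl]furan-2(5H)-one
Conditions: Pd(PPh3)2Cl2 (5 mol %), CO (1 atm), 2,6-lutidine, THF, 45 °C
Reagents that add atoms: carbon monoxide, [C-]#[O+]
Why: Palladium-catalysed carbonylative lactonisation (oxidative addition, CO insertion, capture of the acylpalladium by the cis hydroxyl) closes the butenolide, and the weak base avoids epimerising the γ-stereocentre.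

Step 11
Reactants: 17 (5S)-5-[(1E,6S)-2-(TBS-oxymethyl)-8,8-dimethoxy-6-methyloct-1-en-1-yl]-3-[(oxan-2-yloxy)methyl]furan-2(5H)-one
Product: 18 (5S)-3-(bromomethyl)-5-[(1E,6S)-2-(TBS-oxymethyl)-8,8-dimethoxy-6-methyloct-1-en-1-yl]furan-2(5H)-one
Conditions: CBr4, PPh3, CH2Cl2, 0 → 25 °C
Reagents that add atoms: carbon tetrabromide, BrC(Br)(Br)Br
Why: Direct Appel-type conversion of a THP ether into the bromide (bromophosphonium activation, loss of dihydropyran, SN2 by bromide) under neutral conditions that the TBS ether and acetal tolerate.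

Step 12
Reactants: 18 (5S)-3-(bromomethyl)-5-[(1E,6S)-2-(TBS-oxymethyl)-8,8-dimethoxy-6-methyloct-1-en-1-yl]furan-2(5H)-one
Product: 19 (5S)-3-(bromomethyl)-5-[(1E,6S)-2-(TBS-oxymethyl)-6-methyl-8-oxooct-1-en-1-yl]furan-2(5H)-one
Conditions: Amberlyst-15, acetone–H2O (20:1), 25 °C
Reagents that add atoms: water, O
Why: Mild sulfonic-acid-resin hydrolysis of the dimethyl acetal frees the aldehyde while the primary TBS ether and the allylic bromide survive.

Step 13
Reactants: 19 (5S)-3-(bromomethyl)-5-[(1E,6S)-2-(TBS-oxymethyl)-6-methyl-8-oxooct-1-en-1-yl]furan-2(5H)-one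
Product: 22 (3aR,4S,5E,10S,11aR)-6-(TBS-oxymethyl)-4-hydroxy-10-methyl-3-methylidene-3a,4,7,8,9,10,11,11a-octahydrocyclodeca[b]furan-2(3H)-one, via allylchromium dichloride 20 (not isolated), via hydroxy lactone chromium alkoxide 21 (not isolated)
Conditions: CrCl2 (8 equiv), THF–DMF (4:1), 19 added over 10 h (final 2 mM), 25 °C; then 50 °C, 3 h
Reagents that add atoms: none
Why: Proposed new method: a ring-closing version of the known CrCl2-mediated Barbier (Nozaki–Hiyama-type) allylation of aldehydes by 3-(bromomethyl)butenolides, in which the γ-carbon (C3a) of allylchromium 20 adds to the tethered aldehyde through a chair Zimmerman–Traxler transition state on the butenolide face anti to the C5 side chain (as in the intermolecular reaction, and giving the less strained trans ring fusion), setting C3a and C11a and closing the ten-membered ring, after which the trivalent chromium alkoxide 21 attacks the neighbouring lactone carbonyl (five-membered acyl transfer, closest precedent the translactonisation of β-(hydroxyalkyl)-α-methylene-γ-butyrolactones) so that the trans γ-lactone closes on the non-allylic C11a oxygen and the allylic C4 alkoxide is released.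

Step 14
Reactants: 9 (2Z)-4-(TBS-oxy)-3-iodobut-2-en-1-ol
Product: 23 (2Z)-1,4-bis(TBS-oxy)-2-iodobut-2-ene
Conditions: TBSCl, imidazole, DMF, 25 °C
Reagents that add atoms: tert-butyldimethylsilyl chloride, CC(C)(C)[Si](C)(C)Cl
Why: Standard silylation of the remaining primary alcohol, with the alkene geometry unchanged.

Step 15
Reactants: 23 (2Z)-1,4-bis(TBS-oxy)-2-iodobut-2-ene
Product: 25 (2Z)-4-(TBS-oxy)-2-(TBS-oxymethyl)but-2-enoic acid, via alkenyllithium 24 (not isolated)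
Conditions: t-BuLi (2.1 equiv), Et2O, −78 °C; then CO2, −78 → 0 °C; cold 1 M HCl work-up
Reagents that add atoms: carbon dioxide, O=C=O
Why: Iodine–lithium exchange at −78 °C gives the configurationally stable alkenyllithium 24 with retention, and carboxylation places the carboxyl cis to the C4 silyloxymethyl group as in the target side chain.

Step 16
Reactants: 22 (3aR,4S,5E,10S,11aR)-6-(TBS-oxymethyl)-4-hydroxy-10-methyl-3-methylidene-3a,4,7,8,9,10,11,11a-octahydrocyclodeca[b]furan-2(3H)-one; 25 (2Z)-4-(TBS-oxy)-2-(TBS-oxymethyl)but-2-enoic acid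
Product: 26 [(3aS,4R,5E,10S,11aR)-6-(TBS-oxymethyl)-10-methyl-3-methylidene-2-oxo-2,3,3a,4,7,8,9,10,11,11a-decahydrocyclodeca[b]furan-4-yl] (2Z)-4-(TBS-oxy)-2-(TBS-oxymethyl)but-2-enoate
Conditions: PPh3, DIAD, toluene, 0 → 25 °C
Reagents that add atoms: none
Why: Mitsunobu esterification, in which SN2 displacement of the C4 oxyphosphonium by the carboxylate inverts C4 from S to R (the target configuration) and needs no acyl activation, so the Z-acid neither isomerises nor cyclises.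

Step 17
Reactants: 26 [(3aS,4R,5E,10S,11aR)-6-(TBS-oxymethyl)-10-methyl-3-methylidene-2-oxo-2,3,3a,4,7,8,9,10,11,11a-decahydrocyclodeca[b]furan-4-yl] (2Z)-4-(TBS-oxy)-2-(TBS-oxymethyl)but-2-enoate
Product: 27 [(3aS,4R,5E,10S,11aR)-6-(hydroxymethyl)-10-methyl-3-methylidene-2-oxo-2,3,3a,4,7,8,9,10,11,11a-decahydrocyclodeca[b]furan-4-yl] (2Z)-4-hydroxy-2-(hydroxymethyl)but-2-enoate (CNP0131216.1)
Conditions: HF·pyridine, pyridine, THF, 0 → 25 °C
Reagents that add atoms: none
Why: Pyridine-buffered fluoride cleaves the three primary TBS ethers under near-neutral conditions that spare the α-methylene lactone, the allylic ester and the Z-γ-hydroxy enoate.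

**Compound list**

1 | (S)-citronellal, (3S)-3,7-dimethyloct-6-enal | O=CC[C@@H](C)CCC=C(C)C | starting material
2 | (6S)-8,8-dimethoxy-2,6-dimethyloct-2-ene | COC(OC)C[C@@H](C)CCC=C(C)C | intermediate
3 | (4S)-6,6-dimethoxy-4-methylhexanal | COC(OC)C[C@@H](C)CCC=O | intermediate
4 | (4S)-6,6-dimethoxy-4-methylhexan-1-ol | COC(OC)C[C@@H](C)CCCO | intermediate
5 | (3S)-6-iodo-1,1-dimethoxy-3-methylhexane | COC(OC)C[C@@H](C)CCCI | intermediate
6 | but-2-yne-1,4-diol | OCC#CCO | starting material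
7 | 4-(TBS-oxy)but-2-yn-1-ol | OCC#CCO[Si](C)(C)C(C)(C)C | intermediate
8 | cyclic sodium alkenylaluminate from 7 (2,2-bis(2-methoxyethoxy)-1,2-oxaluminol-3-ene ate complex, Al on the carbon bearing CH2OTBS) | [Na+].COCCO[Al-]1(OCCOC)OCC=C1CO[Si](C)(C)C(C)(C)C | intermediate
9 | (2Z)-4-(TBS-oxy)-3-iodobut-2-en-1-ol | OC/C=C(\I)CO[Si](C)(C)C(C)(C)C | intermediate
10 | (2Z)-4-(TBS-oxy)-3-iodobut-2-enal | O=C/C=C(\I)CO[Si](C)(C)C(C)(C)C | intermediate
11 | [(4S)-6,6-dimethoxy-4-methylhexyl]zinc iodide | COC(OC)C[C@@H](C)CCC[Zn]I | intermediate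
12 | (2E,7S)-3-(TBS-oxymethyl)-9,9-dimethoxy-7-methylnon-2-enal | COC(OC)C[C@@H](C)CCC/C(CO[Si](C)(C)C(C)(C)C)=C\C=O | intermediate
13 | 2-(prop-2-yn-1-yloxy)oxane (THP propargyl ether) | C#CCOC1CCCCO1 | starting material
14 | (4S,5E,10S)-6-(TBS-oxymethyl)-12,12-dimethoxy-10-methyl-1-(oxan-2-yloxy)dodec-5-en-2-yn-4-ol | COC(OC)C[C@@H](C)CCC/C(CO[Si](C)(C)C(C)(C)C)=C\[C@H](O)C#CCOC1CCCCO1 | intermediate
15 | cyclic sodium alkenylaluminate from 14 (Al bound to O4 and C2) | [Na+].COCCO[Al-]1(OCCOC)O[C@@H](/C=C(/CO[Si](C)(C)C(C)(C)C)\CCC[C@H](C)CC(OC)OC)C=C1COC2CCCCO2 | intermediate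
16 | (2Z,4S,5E,10S)-6-(TBS-oxymethyl)-2-iodo-12,12-dimethoxy-10-methyl-1-(oxan-2-yloxy)dodeca-2,5-dien-4-ol | COC(OC)C[C@@H](C)CCC/C(CO[Si](C)(C)C(C)(C)C)=C\[C@H](O)/C=C(\I)COC1CCCCO1 | intermediate
17 | (5S)-5-[(1E,6S)-2-(TBS-oxymethyl)-8,8-dimethoxy-6-methyloct-1-en-1-yl]-3-[(oxan-2-yloxy)methyl]furan-2(5H)-one | COC(OC)C[C@@H](C)CCC/C(CO[Si](C)(C)C(C)(C)C)=C\[C@@H]1OC(=O)C(COC2CCCCO2)=C1 | intermediate
18 | (5S)-3-(bromomethyl)-5-[(1E,6S)-2-(TBS-oxymethyl)-8,8-dimethoxy-6-methyloct-1-en-1-yl]furan-2(5H)-one | COC(OC)C[C@@H](C)CCC/C(CO[Si](C)(C)C(C)(C)C)=C\[C@@H]1OC(=O)C(CBr)=C1 | intermediate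
19 | (5S)-3-(bromomethyl)-5-[(1E,6S)-2-(TBS-oxymethyl)-6-methyl-8-oxooct-1-en-1-yl]furan-2(5H)-one | O=CC[C@@H](C)CCC/C(CO[Si](C)(C)C(C)(C)C)=C\[C@@H]1OC(=O)C(CBr)=C1 | intermediate
20 | ({(5S)-5-[(1E,6S)-2-(TBS-oxymethyl)-6-methyl-8-oxooct-1-en-1-yl]-2-oxo-2,5-dihydrofuran-3-yl}methyl)chromium dichloride | O=CC[C@@H](C)CCC/C(CO[Si](C)(C)C(C)(C)C)=C\[C@@H]1OC(=O)C(C[Cr](Cl)Cl)=C1 | intermediate
21 | {[(3aR,4R,6S,10E,11aS)-10-(TBS-oxymethyl)-6-methyl-3-methylidene-2-oxo-2,3,3a,4,5,6,7,8,9,11a-decahydrocyclodeca[b]furan-4-yl]oxy}chromium dichloride (trans-fused lactone on the allylic oxygen) | C=C1C(=O)O[C@H]2/C=C(/CO[Si](C)(C)C(C)(C)C)\CCC[C@H](C)C[C@@H](O[Cr](Cl)Cl)[C@H]12 | intermediate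
22 | (3aR,4S,5E,10S,11aR)-6-(TBS-oxymethyl)-4-hydroxy-10-methyl-3-methylidene-3a,4,7,8,9,10,11,11a-octahydrocyclodeca[b]furan-2(3H)-one | C=C1C(=O)O[C@@H]2C[C@@H](C)CCC/C(CO[Si](C)(C)C(C)(C)C)=C\[C@H](O)[C@@H]12 | intermediate
23 | (2Z)-1,4-bis(TBS-oxy)-2-iodobut-2-ene | CC(C)(C)[Si](C)(C)OC/C=C(\I)CO[Si](C)(C)C(C)(C)C | intermediate
24 | (2E)-1,4-bis(TBS-oxy)but-2-en-2-yllithium | CC(C)(C)[Si](C)(C)OC/C=C(\[Li])CO[Si](C)(C)C(C)(C)C | intermediate
25 | (2Z)-4-(TBS-oxy)-2-(TBS-oxymethyl)but-2-enoic acid | CC(C)(C)[Si](C)(C)OC/C=C(\C(=O)O)CO[Si](C)(C)C(C)(C)C | intermediate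
26 | [(3aS,4R,5E,10S,11aR)-6-(TBS-oxymethyl)-10-methyl-3-methylidene-2-oxo-2,3,3a,4,7,8,9,10,11,11a-decahydrocyclodeca[b]furan-4-yl] (2Z)-4-(TBS-oxy)-2-(TBS-oxymethyl)but-2-enoate | C=C1C(=O)O[C@@H]2C[C@@H](C)CCC/C(CO[Si](C)(C)C(C)(C)C)=C\[C@@H](OC(=O)/C(=C\CO[Si](C)(C)C(C)(C)C)CO[Si](C)(C)C(C)(C)C)[C@@H]12 | intermediate
27 | [(3aS,4R,5E,10S,11aR)-6-(hydroxymethyl)-10-methyl-3-methylidene-2-oxo-2,3,3a,4,7,8,9,10,11,11a-decahydrocyclodeca[b]furan-4-yl] (2Z)-4-hydroxy-2-(hydroxymethyl)but-2-enoate | C=C1C(=O)O[C@@H]2C[C@@H](C)CCC/C(CO)=C\[C@@H](OC(=O)/C(=C\CO)CO)[C@@H]12 | target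

**Step count and risks**

Total: 17 steps. Longest linear sequence: 12 steps from 1 (steps 1–3, 7–13, 16, 17).

Steps most likely to fail:

Step 13. The allylchromium may add on the other butenolide face (C3a/C11a then epimeric relative to C4), the alkoxide may relactonise only partly, and the allylmetal can lose the lactone carboxylate by β-elimination. The fallback sets out from 16 and returns at 22; it uses an open-chain allylchromium whose new alkoxide can only lactonise onto C11a. Silylation of 16 (Et3SiOTf, 2,6-lutidine) gives the triethylsilyl ether F1. Methoxycarbonylation (Pd(PPh3)2Cl2, CO, MeOH, Et3N) gives the (2Z)-methyl ester F2, which cannot lactonise. CBr4/PPh3 converts the THP ether into the allylic bromide F3, and Amberlyst-15 in wet acetone frees the aldehyde F4. CrCl2 in THF–DMF at high dilution then closes the carbocycle and the lactone directly, with Felkin-type control by the C4 silyloxy group and anti addition, giving the silyl-protected lactone F5. Selective removal of the secondary TES group (HF·pyridine/pyridine, 0 °C) gives 22.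

Step 16. The hindered, macrocyclic allylic alcohol may eliminate, react SN2′, or PPh3 may add to the α-methylene lactone. The fallback sets out from 22 and returns at 26 and inverts C4 without phosphine. MsCl/Et3N at −20 °C gives the mesylate F6. It is displaced by the caesium carboxylate F7 (from 25 and Cs2CO3) in DMF with 18-crown-6 by SN2 to give 26.

Step 11. The one-step THP-to-bromide exchange may attack the acetal or let PPh3 alkylate on the product bromide. The fallback sets out from 17 and returns at 18. PPTS in MeOH removes the THP group (the dimethyl acetal is degenerate in methanol) to give the hydroxymethyl butenolide F8. MsCl/Et3N gives the mesylate F9, and LiBr in THF gives 18.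

**Further compounds**

F1 | step 13 | (2Z,4S,5E,10S)-6-(TBS-oxymethyl)-2-iodo-12,12-dimethoxy-10-methyl-1-(oxan-2-yloxy)-4-(TES-oxy)dodeca-2,5-diene | COC(OC)C[C@@H](C)CCC/C(CO[Si](C)(C)C(C)(C)C)=C\[C@H](O[Si](CC)(CC)CC)/C=C(\I)COC1CCCCO1
F2 | step 13 | methyl (2Z,4S,5E,10S)-6-(TBS-oxymethyl)-12,12-dimethoxy-10-methyl-2-[(oxan-2-yloxy)methyl]-4-(TES-oxy)dodeca-2,5-dienoate | COC(OC)C[C@@H](C)CCC/C(CO[Si](C)(C)C(C)(C)C)=C\[C@H](O[Si](CC)(CC)CC)/C=C(\C(=O)OC)COC1CCCCO1
F3 | step 13 | methyl (2E,4S,5E,10S)-2-(bromomethyl)-6-(TBS-oxymethyl)-12,12-dimethoxy-10-methyl-4-(TES-oxy)dodeca-2,5-dienoate | COC(OC)C[C@@H](C)CCC/C(CO[Si](C)(C)C(C)(C)C)=C\[C@H](O[Si](CC)(CC)CC)/C=C(\C(=O)OC)CBr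
F4 | step 13 | methyl (2E,4S,5E,10S)-2-(bromomethyl)-6-(TBS-oxymethyl)-10-methyl-12-oxo-4-(TES-oxy)dodeca-2,5-dienoate | O=CC[C@@H](C)CCC/C(CO[Si](C)(C)C(C)(C)C)=C\[C@H](O[Si](CC)(CC)CC)/C=C(\C(=O)OC)CBr
F5 | step 13 | (3aS,4S,5E,10S,11aR)-6-(TBS-oxymethyl)-10-methyl-3-methylidene-4-(TES-oxy)-3a,4,7,8,9,10,11,11a-octahydrocyclodeca[b]furan-2(3H)-one | C=C1C(=O)O[C@@H]2C[C@@H](C)CCC/C(CO[Si](C)(C)C(C)(C)C)=C\[C@H](O[Si](CC)(CC)CC)[C@@H]12
F6 | step 16 | (3aS,4S,5E,10S,11aR)-6-(TBS-oxymethyl)-10-methyl-3-methylidene-2-oxo-2,3,3a,4,7,8,9,10,11,11a-decahydrocyclodeca[b]furan-4-yl methanesulfonate | C=C1C(=O)O[C@@H]2C[C@@H](C)CCC/C(CO[Si](C)(C)C(C)(C)C)=C\[C@H](OS(C)(=O)=O)[C@@H]12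
F7 | step 16 | caesium (2Z)-4-(TBS-oxy)-2-(TBS-oxymethyl)but-2-enoate | [Cs+].[O-]C(=O)/C(=C\CO[Si](C)(C)C(C)(C)C)CO[Si](C)(C)C(C)(C)C
F8 | step 11 | (5S)-5-[(1E,6S)-2-(TBS-oxymethyl)-8,8-dimethoxy-6-methyloct-1-en-1-yl]-3-(hydroxymethyl)furan-2(5H)-one | COC(OC)C[C@@H](C)CCC/C(CO[Si](C)(C)C(C)(C)C)=C\[C@@H]1OC(=O)C(CO)=C1
F9 | step 11 | {(5S)-5-[(1E,6S)-2-(TBS-oxymethyl)-8,8-dimethoxy-6-methyloct-1-en-1-yl]-2-oxo-2,5-dihydrofuran-3-yl}methyl methanesulfonate | COC(OC)C[C@@H](C)CCC/C(CO[Si](C)(C)C(C)(C)C)=C\[C@@H]1OC(=O)C(COS(C)(=O)=O)=C1
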